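The target is a 3(2H)-furanone bridged across a germacranolide. Its furanone carbonyl C1 and the ester-bearing C8 are 1,4-related through the quaternary, oxygen-bearing C10, which is the signature of a Stetter product. The route therefore closes the five-membered O–C10–C1–C2–C3 ring by an enantioselective intramolecular Stetter reaction: the acyl-anion equivalent of a C1 aldehyde adds to C10 of a tethered (E)-β-alkoxycrotonate, creating the C1–C10 bond, the quaternary stereocentre and the C1/C8 dicarbonyl pattern in one operation. The precursor is an acyclic aldehyde–vinylogous carbonate built by oxa-Michael addition. A zinc Barbier union with a bromomethyl butenolide, Mitsunobu esterification and ring-closing metathesis complete the skeleton.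

Key step: step 6

Remark (numbering): germacrane numbering is used throughout: C1 furanone C=O, C2 furanone CH, C3 furanone O-bearing sp2 carbon, C4=C5 ring alkene, C6 lactone CH–O, C7, C8 ester carbinol, C9 CH2, C10 quaternary C–O, C11–C13 methylene lactone.
Assumption: 3-[(tert-butyldimethylsilyl)oxy]propanal and (4E)-hexa-1,4-dien-3-ol are taken as purchasable; the second is otherwise one step from crotonaldehyde and vinylmagnesium bromide.

Step 1
Reactants: 1 3-[(tert-butyldimethylsilyl)oxy]propanal; 2 isopropenylmagnesium bromide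
Product: 3 rac-5-[(tert-butyldimethylsilyl)oxy]-2-methylpent-1-en-3-ol
Conditions: THF, −78 → 0 °C; aq. NH4Cl
Reagents that add atoms: none
Why: Grignard 1,2-addition of an alkenylmagnesium halide to an aldehyde; the carbinol centre (later C3) forms as a racemate and is resolved in step 2.

Step 2
Reactants: 3 rac-5-[(tert-butyldimethylsilyl)oxy]-2-methylpent-1-en-3-ol
Product: 4 (3S)-5-[(tert-butyldimethylsilyl)oxy]-2-methylpent-1-en-3-ol
Conditions: Ti(OiPr)4 (0.15 equiv), D-(−)-DIPT (0.2 equiv), t-BuOOH (0.6 equiv), 4 Å MS, CH2Cl2, −20 °C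
Reagents that add atoms: none
Why: Sharpless kinetic resolution: with D-(−)-tartrate the (R)-allylic alcohol should be epoxidised fast to its erythro epoxy alcohol, so that the (S)-alcohol is recovered; this sacrificial centre later reinforces the facial bias of the ring closure.

Step 3
Reactants: 4 (3S)-5-[(tert-butyldimethylsilyl)oxy]-2-methylpent-1-en-3-ol; 5 ethyl but-2-ynoate
Product: 6 ethyl (2E)-3-{[(3S)-5-[(tert-butyldimethylsilyl)oxy]-2-methylpent-1-en-3-yl]oxy}but-2-enoate
Conditions: PMe3 (0.2 equiv), CH2Cl2, 0 → 23 °C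
Reagents that add atoms: none
Why: Phosphine-catalysed oxa-Michael addition of an alcohol to a 2-alkynoate, which should give the (E)-β-alkoxycrotonate; the carbinol centre is not touched.

Step 4
Reactants: 6 ethyl (2E)-3-{[(3S)-5-[(tert-butyldimethylsilyl)oxy]-2-methylpent-1-en-3-yl]oxy}but-2-enoate
Product: 7 ethyl (2E)-3-{[(3S)-5-hydroxy-2-methylpent-1-en-3-yl]oxy}but-2-enoate
Conditions: HF·pyridine, pyridine, THF, 0 °C
Reagents that add atoms: none
Why: Fluoride cleavage of a primary silyl ether under weakly acidic conditions, which should leave the vinylogous carbonate intact and avoid base-induced intramolecular oxa-Michael addition of the freed hydroxyl.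

Step 5
Reactants: 7 ethyl (2E)-3-{[(3S)-5-hydroxy-2-methylpent-1-en-3-yl]oxy}but-2-enoate
Product: 8 ethyl (2E)-3-{[(3S)-2-methyl-5-oxopent-1-en-3-yl]oxy}but-2-enoate
Conditions: Dess–Martin periodinane, NaHCO3, CH2Cl2, 0 → 23 °C; used at once
Reagents that add atoms: none
Why: Dess–Martin oxidation of a primary alcohol to the aldehyde under buffered, non-basic conditions, so that the β-alkoxy aldehyde should not eliminate.

Step 6
Reactants: 8 ethyl (2E)-3-{[(3S)-2-methyl-5-oxopent-1-en-3-yl]oxy}but-2-enoate
Product: 9 ethyl 2-[(2S,5S)-2-methyl-3-oxo-5-(prop-1-en-2-yl)oxolan-2-yl]acetate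
Conditions: aminoindanol-derived N-pentafluorophenyl triazolium tetrafluoroborate (15 mol%, the antipode that delivers 2S), KHMDS (15 mol%), toluene, 23 °C
Reagents that add atoms: none
Why: The triazolylidene adds to the aldehyde C1 to give a Breslow intermediate, whose nucleophilic C1 adds in a conjugate sense to C10, the β-carbon of the tethered (E)-β-alkoxycrotonate, and proton transfer with loss of the carbene gives the 1,4-keto ester. The closest known reaction type is the asymmetric intramolecular Stetter reaction of aldehydes tethered through oxygen to β,β-disubstituted acrylates, which gives 2,2-disubstituted 3-oxo oxygen heterocycles with a quaternary stereocentre. The oxolan-3-one ring (O–C10–C1–C2–C3) closes in the 5-exo-trig mode. The new quaternary centre C10 is set by the chiral carbene, which shields one face of the (E)-alkene, and the (S)-centre at C3 should reinforce this because a 2,5-cis arrangement of the isopropenyl group and the acetate arm is favoured in the envelope transition state. The step needs acyl-anion addition to win over base-induced loss of the β-alkoxy group, over aldehyde self-condensation and over attack on the ester; the 5-exo geometry, the defined (E)-geometry of the acceptor and the substoichiometric base (consumed in forming the carbene) should secure this.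

Step 7
Reactants: 9 ethyl 2-[(2S,5S)-2-methyl-3-oxo-5-(prop-1-en-2-yl)oxolan-2-yl]acetate
Product: 10 2-[(2S,5S)-3-hydroxy-2-methyl-5-(prop-1-en-2-yl)oxolan-2-yl]ethan-1-ol (both C3 epimers)
Conditions: LiAlH4, THF, −78 → 0 °C; Rochelle salt work-up
Reagents that add atoms: none
Why: Hydride reduction of ester and ketone together; the new ring carbinol centre is of no consequence because it is reoxidised in step 8, and the quaternary centre cannot epimerise.

Step 8
Reactants: 10 2-[(2S,5S)-3-hydroxy-2-methyl-5-(prop-1-en-2-yl)oxolan-2-yl]ethan-1-ol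
Product: 11 2-[(2S,5S)-2-methyl-3-oxo-5-(prop-1-en-2-yl)oxolan-2-yl]acetaldehyde
Conditions: (COCl)2, DMSO, CH2Cl2, −78 °C; then Et3N, −78 → 0 °C
Reagents that add atoms: none
Why: Swern oxidation, in which both hydroxyls are activated before the base is added, so that the 1,4-diol should go to the keto aldehyde without passing through a lactol that could be oxidised to a lactone.

Step 9
Reactants: 11 2-[(2S,5S)-2-methyl-3-oxo-5-(prop-1-en-2-yl)oxolan-2-yl]acetaldehyde
Product: 12 2-[(2S)-2-methyl-3-oxo-5-(prop-1-en-2-yl)-2,3-dihydrofuran-2-yl]acetaldehyde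
Conditions: IBX (2.5 equiv), DMSO, 70 °C
Reagents that add atoms: none
Why: IBX-mediated α,β-dehydrogenation of a ketone; only C2–C3 can be desaturated (C10 is quaternary and the aldehyde has no β-hydrogen), the product is a stable vinylogous ester, and the sacrificial C3 centre disappears.

Step 10
Reactants: 13 rac-(4E)-hexa-1,4-dien-3-ol
Product: 14 (3S,4E)-hexa-1,4-dien-3-ol
Conditions: Ti(OiPr)4 (0.15 equiv), D-(−)-DIPT (0.2 equiv), t-BuOOH (0.6 equiv), 4 Å MS, CH2Cl2, −20 °C
Reagents that add atoms: none
Why: Sharpless kinetic resolution: the (R)-enantiomer should be epoxidised fast at its matched, more nucleophilic (E)-propenyl group, whereas the only matched olefin of the (S)-enantiomer is the much slower vinyl group, so that the (S)-alcohol is recovered.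

Step 11
Reactants: 14 (3S,4E)-hexa-1,4-dien-3-ol; 15 2-(bromomethyl)prop-2-enoic acid
Product: 16 (3S,4E)-hexa-1,4-dien-3-yl 2-(bromomethyl)prop-2-enoate
Conditions: DCC, DMAP (5 mol%), CH2Cl2, 0 °C
Reagents that add atoms: none
Why: Steglich esterification with retention at the carbinol carbon; low temperature and a catalytic amount of DMAP should limit alkylation of the base by the allylic bromide.

Step 12
Reactants: 16 (3S,4E)-hexa-1,4-dien-3-yl 2-(bromomethyl)prop-2-enoate
Product: 17 (5R)-3-(bromomethyl)-5-[(1E)-prop-1-en-1-yl]furan-2(5H)-one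
Conditions: Grubbs second-generation catalyst (5 mol%), CH2Cl2 (5 mM), 40 °C
Reagents that add atoms: none
Why: Ring-closing metathesis of an allylic acrylate to a butenolide: ruthenium should load on the monosubstituted vinyl group and close on the acrylate with loss of ethene, leaving the propenyl group and the stereocentre untouched (S becomes R only through the CIP ranking).

Step 13
Reactants: 12 2-[(2S)-2-methyl-3-oxo-5-(prop-1-en-2-yl)-2,3-dihydrofuran-2-yl]acetaldehyde; 17 (5R)-3-(bromomethyl)-5-[(1E)-prop-1-en-1-yl]furan-2(5H)-one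
Product: 19 (4R,5R)-4-{(1S)-1-hydroxy-2-[(2S)-2-methyl-3-oxo-5-(prop-1-en-2-yl)-2,3-dihydrofuran-2-yl]ethyl}-3-methylidene-5-[(1E)-prop-1-en-1-yl]oxolan-2-one, via allylzinc bromide 18 (not isolated)
Conditions: Zn dust, THF/sat. aq. NH4Cl (2:1), 0 → 23 °C
Reagents that add atoms: none
Why: Zinc Barbier allylation of an aldehyde with a 3-(bromomethyl)furan-2(5H)-one: the allylzinc should add through its γ-carbon (C7) anti to the propenyl group on C6, giving the trans-lactone, and a closed chair transition state with the ring-locked (E)-type γ-substituent should give the anti (8S) carbinol, the epimer needed for inversion in step 14.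

Step 14
Reactants: 19 the (8S)-alcohol from step 13; 20 3-methylbutanoic acid
Product: 21 (1R)-2-[(2S)-2-methyl-3-oxo-5-(prop-1-en-2-yl)-2,3-dihydrofuran-2-yl]-1-{(2R,3R)-4-methylidene-5-oxo-2-[(1E)-prop-1-en-1-yl]oxolan-3-yl}ethyl 3-methylbutanoate
Conditions: PPh3, DIAD, toluene, 0 → 23 °C
Reagents that add atoms: none
Why: Mitsunobu esterification: SN2 displacement of the oxyphosphonium group by the carboxylate with inversion should set (8R) and install the isovalerate in one step.

Step 15
Reactants: 21 the diene ester from step 14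
Product: 22 CNP0409052.1, (6R,7R,8R,10S)-8-(3-methylbutanoyloxy)-1-oxo-3,10-epoxygermacra-2,4(Z),11(13)-trien-12,6-olide
Conditions: Hoveyda–Grubbs second-generation catalyst (20 mol%, in portions), toluene (1 mM), 100 °C
Reagents that add atoms: none
Why: Ring-closing metathesis: ruthenium should load on the propenyl group and close on the furanone isopropenyl group with loss of propene, giving the nine-membered oxacycle (ten-membered carbocycle) in which only the (Z)-C4=C5 alkene is possible; the electron-poor 1,1-disubstituted exo-methylene group should not take part, and closure of an oxonin ring onto a 5-isopropenyl-3(2H)-furanone is a known type of macrocyclic RCM.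

Compound list
1 | 3-[(tert-butyldimethylsilyl)oxy]propanal | O=CCCO[Si](C)(C)C(C)(C)C | starting material
2 | isopropenylmagnesium bromide | C=C(C)[Mg]Br | starting material
3 | rac-5-[(tert-butyldimethylsilyl)oxy]-2-methylpent-1-en-3-ol | C=C(C)C(O)CCO[Si](C)(C)C(C)(C)C | intermediate
4 | (3S)-5-[(tert-butyldimethylsilyl)oxy]-2-methylpent-1-en-3-ol | C=C(C)[C@@H](O)CCO[Si](C)(C)C(C)(C)C | intermediate
5 | ethyl but-2-ynoate | CC#CC(=O)OCC | starting material
6 | ethyl (2E)-3-{[(3S)-5-[(tert-butyldimethylsilyl)oxy]-2-methylpent-1-en-3-yl]oxy}but-2-enoate | CCOC(=O)/C=C(\C)O[C@@H](CCO[Si](C)(C)C(C)(C)C)C(C)=C | intermediate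
7 | ethyl (2E)-3-{[(3S)-5-hydroxy-2-methylpent-1-en-3-yl]oxy}but-2-enoate | CCOC(=O)/C=C(\C)O[C@@H](CCO)C(C)=C | intermediate
8 | ethyl (2E)-3-{[(3S)-2-methyl-5-oxopent-1-en-3-yl]oxy}but-2-enoate | CCOC(=O)/C=C(\C)O[C@@H](CC=O)C(C)=C | intermediate
9 | ethyl 2-[(2S,5S)-2-methyl-3-oxo-5-(prop-1-en-2-yl)oxolan-2-yl]acetate | CCOC(=O)C[C@]1(C)O[C@H](C(C)=C)CC1=O | intermediate
10 | 2-[(2S,5S)-3-hydroxy-2-methyl-5-(prop-1-en-2-yl)oxolan-2-yl]ethan-1-ol (C3 epimers) | OCC[C@]1(C)O[C@H](C(C)=C)CC1O | intermediate
11 | 2-[(2S,5S)-2-methyl-3-oxo-5-(prop-1-en-2-yl)oxolan-2-yl]acetaldehyde | O=CC[C@]1(C)O[C@H](C(C)=C)CC1=O | intermediate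
12 | 2-[(2S)-2-methyl-3-oxo-5-(prop-1-en-2-yl)-2,3-dihydrofuran-2-yl]acetaldehyde | O=CC[C@]1(C)OC(C(C)=C)=CC1=O | intermediate
13 | rac-(4E)-hexa-1,4-dien-3-ol | C/C=C/C(O)C=C | starting material
14 | (3S,4E)-hexa-1,4-dien-3-ol | C/C=C/[C@@H](O)C=C | intermediate
15 | 2-(bromomethyl)prop-2-enoic acid | C=C(CBr)C(=O)O | starting material
16 | (3S,4E)-hexa-1,4-dien-3-yl 2-(bromomethyl)prop-2-enoate | C/C=C/[C@@H](OC(=O)C(=C)CBr)C=C | intermediate
17 | (5R)-3-(bromomethyl)-5-[(1E)-prop-1-en-1-yl]furan-2(5H)-one | C/C=C/[C@@H]1C=C(CBr)C(=O)O1 | intermediate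
18 | {(5R)-2-oxo-5-[(1E)-prop-1-en-1-yl]-2,5-dihydrofuran-3-yl}methylzinc bromide | C/C=C/[C@@H]1C=C(C[Zn]Br)C(=O)O1 | intermediate
19 | (4R,5R)-4-{(1S)-1-hydroxy-2-[(2S)-2-methyl-3-oxo-5-(prop-1-en-2-yl)-2,3-dihydrofuran-2-yl]ethyl}-3-methylidene-5-[(1E)-prop-1-en-1-yl]oxolan-2-one | C=C1C(=O)O[C@H](/C=C/C)[C@H]1[C@@H](O)C[C@]1(C)OC(C(C)=C)=CC1=O | intermediate
20 | 3-methylbutanoic acid | CC(C)CC(=O)O | starting material
21 | (1R)-2-[(2S)-2-methyl-3-oxo-5-(prop-1-en-2-yl)-2,3-dihydrofuran-2-yl]-1-{(2R,3R)-4-methylidene-5-oxo-2-[(1E)-prop-1-en-1-yl]oxolan-3-yl}ethyl 3-methylbutanoate | C=C1C(=O)O[C@H](/C=C/C)[C@H]1[C@H](OC(=O)CC(C)C)C[C@]1(C)OC(C(C)=C)=CC1=O | intermediate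
22 | CNP0409052.1, (6R,7R,8R,10S)-8-(3-methylbutanoyloxy)-1-oxo-3,10-epoxygermacra-2,4(Z),11(13)-trien-12,6-olide | C=C1C(=O)O[C@@H]2/C=C(/C)C3=CC(=O)[C@](C)(C[C@@H](OC(=O)CC(C)C)[C@@H]12)O3 | target

Total step count: 15. Longest linear sequence: 12 (steps 1–9, then 13–15); steps 10–12 form the side branch to butenolide 17.

Steps most likely to fail

1. Step 6 (Stetter ring closure). The β-alkoxy aldehyde may lose its vinylogous-carbonate oxygen by E1cB elimination under the basic carbene conditions, or the catalyst may not control the alkene face well enough. Fallback by a neutral radical route, setting out from 8: Pinnick oxidation (NaClO2, NaH2PO4, 2-methyl-2-butene, t-BuOH/H2O) should give (3S)-3-{[(2E)-4-ethoxy-4-oxobut-2-en-2-yl]oxy}-4-methylpent-4-enoic acid F1. Diphenyl diselenide and PBu3 should convert this into the Se-phenyl selenoester F2. Tris(trimethylsilyl)silane with Et3B/air in benzene at 23 °C should then generate the acyl radical, which closes 5-exo-trig onto the β-alkoxyacrylate; the C3 centre should direct the 2,5-cis ring. The route is rejoined at 9.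

2. Step 15 (macrocyclic RCM). Ruthenium may fail to engage the conjugated, 1,1-disubstituted isopropenyl group in a strained nine-membered transition state, so that oligomerisation and catalyst decay take over. Fallback, setting out from 19: the ring closure is moved ahead of the esterification. The free (8S)-alcohol 19 carries a smaller, hydrogen-bond-donating C8 substituent and a different conformational bias; with Hoveyda–Grubbs II (toluene, 100 °C, high dilution) it should give the macrocyclic alcohol (6R,7R,8S,10S)-8-hydroxy-1-oxo-3,10-epoxygermacra-2,4(Z),11(13)-trien-12,6-olide F3. Mitsunobu esterification of this alcohol with 20 (PPh3, DIAD) then inverts C8 and returns to the route at 22.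

3. Step 14 (Mitsunobu inversion). The hindered carbinol may eliminate or react with retention, or the phosphine may add to the exo-methylene lactone. Fallback by oxidation and reduction, setting out from 19: Dess–Martin oxidation should give the ketone (4S,5R)-3-methylidene-4-{[(2S)-2-methyl-3-oxo-5-(prop-1-en-2-yl)-2,3-dihydrofuran-2-yl]acetyl}-5-[(1E)-prop-1-en-1-yl]oxolan-2-one F4. Reagent-controlled CBS reduction (oxazaborolidine antipode chosen for the 8R carbinol, catecholborane, −78 °C) should give the (8R)-alcohol (4R,5R)-4-{(1R)-1-hydroxy-2-[(2S)-2-methyl-3-oxo-5-(prop-1-en-2-yl)-2,3-dihydrofuran-2-yl]ethyl}-3-methylidene-5-[(1E)-prop-1-en-1-yl]oxolan-2-one F5. Acylation with 3-methylbutanoic anhydride and DMAP returns to the route at 21.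

Further compounds
F1 | step 6 | (3S)-3-{[(2E)-4-ethoxy-4-oxobut-2-en-2-yl]oxy}-4-methylpent-4-enoic acid | CCOC(=O)/C=C(\C)O[C@@H](CC(=O)O)C(C)=C
F2 | step 6 | Se-phenyl (3S)-3-{[(2E)-4-ethoxy-4-oxobut-2-en-2-yl]oxy}-4-methylpent-4-eneselenoate | CCOC(=O)/C=C(\C)O[C@@H](CC(=O)[Se]c1ccccc1)C(C)=C
F3 | step 15 | (6R,7R,8S,10S)-8-hydroxy-1-oxo-3,10-epoxygermacra-2,4(Z),11(13)-trien-12,6-olide | C=C1C(=O)O[C@@H]2/C=C(/C)C3=CC(=O)[C@](C)(C[C@H](O)[C@@H]12)O3
F4 | step 14 | (4S,5R)-3-methylidene-4-{[(2S)-2-methyl-3-oxo-5-(prop-1-en-2-yl)-2,3-dihydrofuran-2-yl]acetyl}-5-[(1E)-prop-1-en-1-yl]oxolan-2-one | C=C1C(=O)O[C@H](/C=C/C)[C@H]1C(=O)C[C@]1(C)OC(C(C)=C)=CC1=O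
F5 | step 14 | (4R,5R)-4-{(1R)-1-hydroxy-2-[(2S)-2-methyl-3-oxo-5-(prop-1-en-2-yl)-2,3-dihydrofuran-2-yl]ethyl}-3-methylidene-5-[(1E)-prop-1-en-1-yl]oxolan-2-one | C=C1C(=O)O[C@H](/C=C/C)[C@H]1[C@H](O)C[C@]1(C)OC(C(C)=C)=CC1=O
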